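The target is a β-hydroxy ketone: the tertiary C3–OH and the aroyl carbonyl on C4 sit cis on the butyrolactone ring. Everything rests on tying the C3 oxygen to that carbonyl carbon in a four-membered lactone fused across C3–C4, then opening it with an aryl nucleophile. In one operation 4-benzyloxy-3-methoxyphenyllithium attacks the strained acyl carbon of a (1S,5S)-5-arylmethyl-3,6-dioxabicyclo[3.2.0]heptane-4,7-dione. The aryl–carbonyl bond forms, the C3 hydroxyl is released, and both stereocentres, locked by the cis ring fusion, are delivered intact. The bis-lactone is built from (S)-malic acid by Seebach benzylation, then one-flask hydroxymethylation, transacylation and silver-promoted β-lactonisation.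

Key step: step 5

Remark on numbering: O1, C2 (lactone C=O), C3 (carbinol carbon), C4 (CH) and C5 (CH2) refer to the butyrolactone ring of the target.
Assumption: 4-(benzyloxy)-3-methoxybenzyl bromide (3) is taken as a catalogue compound; if it is not in stock it is one step (PBr3) from the catalogue alcohol.

Step 1
Reactants: 1 (S)-malic acid
Product: 2 [(2S,4S)-2-tert-butyl-5-oxo-1,3-dioxolan-4-yl]acetic acid
Conditions: t-BuCHO (2 equiv), TsOH·H2O (cat.), H2SO4 (cat.), pentane, reflux, Dean–Stark; recrystallisation
Reagents that add atoms: pivalaldehyde CC(C)(C)C=O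
Why: Acid-catalysed acetalisation of the α-hydroxy acid unit (Seebach template); the five-membered dioxolanone is favoured over the dioxanone, and the cis (2S,4S) acetal, whose acetal carbon is set by the existing carbinol centre, should be obtained pure by crystallisation.

Step 2
Reactants: 2 [(2S,4S)-2-tert-butyl-5-oxo-1,3-dioxolan-4-yl]acetic acid; 3 4-(benzyloxy)-3-methoxybenzyl bromide
Product: 4 2-[(2S,4S)-4-[4-(benzyloxy)-3-methoxybenzyl]-2-tert-butyl-5-oxo-1,3-dioxolan-4-yl]acetic acid
Conditions: LiHMDS (2.1 equiv), THF, −78 °C; then 3, −78 → −20 °C; aq. HCl work-up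
Reagents that add atoms: none
Why: Seebach self-regeneration of stereocentres: the dianion (carboxylate plus dioxolanone enolate) is alkylated on the face anti to the tert-butyl group, so the benzyl group replaces H with retention and the quaternary carbinol carbon (C3 of the target) is set as S.

Step 3
Reactants: 4 2-[(2S,4S)-4-[4-(benzyloxy)-3-methoxybenzyl]-2-tert-butyl-5-oxo-1,3-dioxolan-4-yl]acetic acid
Product: 5 S-phenyl 2-[(2S,4S)-4-[4-(benzyloxy)-3-methoxybenzyl]-2-tert-butyl-5-oxo-1,3-dioxolan-4-yl]ethanethioate
Conditions: PhSH, DCC, DMAP (cat.), CH2Cl2, 0 °C → rt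
Reagents that add atoms: thiophenol Sc1ccccc1
Why: Steglich-type DCC/DMAP thioesterification of the side-chain acid; no stereocentre is involved, and the thiophenyl ester gives both an easily enolised α-CH2 and an acyl group that a thiophile can activate.

Step 4
Reactants: 5 S-phenyl 2-[(2S,4S)-4-[4-(benzyloxy)-3-methoxybenzyl]-2-tert-butyl-5-oxo-1,3-dioxolan-4-yl]ethanethioate
Product: 8 (1S,5S)-5-[4-(benzyloxy)-3-methoxybenzyl]-3,6-dioxabicyclo[3.2.0]heptane-4,7-dione, via aldolate 6 (not isolated), via lactone alkoxide 7 (not isolated)
Conditions: LiHMDS (1.05 equiv), THF, −78 °C; CH2O (monomeric, titrated THF solution, 1.1 equiv), −78 → 0 °C; then AgOCOCF3 (1.2 equiv), 0 °C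
Reagents that add atoms: formaldehyde C=O
Why: Three known events are run in one flask: hydroxymethylation of the lithium thiol-ester enolate with formaldehyde, 5-exo-trig transacylation of the new primary alkoxide onto the dioxolanone carbonyl (forms the γ-lactone, expels pivalaldehyde and unveils the C3 alkoxide), and Ag(I)-promoted lactonisation of the thiol ester (Masamune-type thiophile activation) to the oxetan-2-one; the four-membered ring can only close cis, so C4 is set as S relative to the Seebach-derived C3, and the epimer that cannot close should be returned through reversible enolisation of the activated thiol ester.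

Step 5
Reactants: 8 (1S,5S)-5-[4-(benzyloxy)-3-methoxybenzyl]-3,6-dioxabicyclo[3.2.0]heptane-4,7-dione; 9 1-(benzyloxy)-4-bromo-2-methoxybenzene
Product: 11 (3S,4S)-3-[4-(benzyloxy)-3-methoxybenzyl]-4-[4-(benzyloxy)-3-methoxybenzoyl]-3-hydroxydihydrofuran-2(3H)-one, via aryllithium 10 (not isolated)
Conditions: 9, n-BuLi (1.0 equiv), THF, −78 °C; this solution added slowly to 8 (1.0 equiv), THF, −78 °C; AcOH quench at −78 °C
Reagents that add atoms: none
Why: The aryllithium adds to the strained oxetan-2-one carbonyl (C7 of the bicycle) and the tetrahedral intermediate collapses by cleavage of the acyl C–O bond, releasing the strain of the four-membered ring and unveiling the C3 alkoxide and the aryl ketone as a lithium aldolate, which is protonated cold. The closest known reaction type is the acyl–oxygen opening of β-lactones by organolithium, Grignard and lithiated phosphonate reagents to β-hydroxy ketones, together with the mono-addition of aryllithiums to lactones at −78 °C. No ring is closed: the four-membered ring is opened and the γ-lactone is left intact. No stereocentre is created: C3 and C4 come from 8, where the cis ring fusion fixed them, and no bond to either is broken, so the cis OH/aroyl (trans benzyl/aroyl) relationship is transferred unchanged. The step needs chemoselectivity for the β-lactone carbonyl over the γ-lactone carbonyl and over the product ketone; this should be secured by the higher electrophilicity of the strained lactone with its α-acyloxy-stabilised alkoxide leaving group, the shielding of the γ-lactone carbonyl by quaternary C3, the deactivated electron-rich ketone held as an aldolate, and inverse addition of one equivalent at −78 °C.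

Step 6
Reactants: 11 (3S,4S)-3-[4-(benzyloxy)-3-methoxybenzyl]-4-[4-(benzyloxy)-3-methoxybenzoyl]-3-hydroxydihydrofuran-2(3H)-one
Product: 12 (3S,4S)-3-hydroxy-3-(4-hydroxy-3-methoxybenzyl)-4-(4-hydroxy-3-methoxybenzoyl)dihydrofuran-2(3H)-one
Conditions: H2 (1 atm), 10% Pd/C, EtOAc, rt
Reagents that add atoms: none
Why: Catalytic hydrogenolysis of the two aryl benzyl ethers under neutral conditions; the lactone and tertiary alcohol are inert, the aryl ketone should be reduced far more slowly than the O-benzyl groups are cleaved, and no base is present that could epimerise C4 or start a retro-aldol.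

Compound list
1 | (S)-malic acid | O[C@@H](CC(=O)O)C(=O)O | starting material
2 | [(2S,4S)-2-tert-butyl-5-oxo-1,3-dioxolan-4-yl]acetic acid | CC(C)(C)[C@H]1O[C@@H](CC(=O)O)C(=O)O1 | intermediate
3 | 4-(benzyloxy)-3-methoxybenzyl bromide | COc1cc(CBr)ccc1OCc1ccccc1 | starting material
4 | 2-[(2S,4S)-4-[4-(benzyloxy)-3-methoxybenzyl]-2-tert-butyl-5-oxo-1,3-dioxolan-4-yl]acetic acid | CC(C)(C)[C@H]1O[C@@](Cc2ccc(OCc3ccccc3)c(OC)c2)(CC(=O)O)C(=O)O1 | intermediate
5 | S-phenyl 2-[(2S,4S)-4-[4-(benzyloxy)-3-methoxybenzyl]-2-tert-butyl-5-oxo-1,3-dioxolan-4-yl]ethanethioate | CC(C)(C)[C@H]1O[C@@](Cc2ccc(OCc3ccccc3)c(OC)c2)(CC(=O)Sc2ccccc2)C(=O)O1 | intermediate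
6 | lithium alkoxide of S-phenyl 2-[(2S,4S)-4-[4-(benzyloxy)-3-methoxybenzyl]-2-tert-butyl-5-oxo-1,3-dioxolan-4-yl]-3-hydroxypropanethioate (both epimers at the new CH) | CC(C)(C)[C@H]1O[C@@](Cc2ccc(OCc3ccccc3)c(OC)c2)(C(CO[Li])C(=O)Sc2ccccc2)C(=O)O1 | intermediate (not isolated)
7 | lithium alkoxide of S-phenyl (4S)-4-[4-(benzyloxy)-3-methoxybenzyl]-4-hydroxy-5-oxotetrahydrofuran-3-carbothioate (both C3 epimers) | COc1cc(C[C@@]2(O[Li])C(=O)OCC2C(=O)Sc2ccccc2)ccc1OCc1ccccc1 | intermediate (not isolated)
8 | (1S,5S)-5-[4-(benzyloxy)-3-methoxybenzyl]-3,6-dioxabicyclo[3.2.0]heptane-4,7-dione | COc1cc(C[C@@]2(OC3=O)C(=O)OC[C@@H]23)ccc1OCc1ccccc1 | intermediate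
9 | 1-(benzyloxy)-4-bromo-2-methoxybenzene | COc1cc(Br)ccc1OCc1ccccc1 | starting material
10 | [4-(benzyloxy)-3-methoxyphenyl]lithium | [Li]c1ccc(OCc2ccccc2)c(OC)c1 | intermediate (not isolated)
11 | (3S,4S)-3-[4-(benzyloxy)-3-methoxybenzyl]-4-[4-(benzyloxy)-3-methoxybenzoyl]-3-hydroxydihydrofuran-2(3H)-one | COc1cc(C[C@@]2(O)C(=O)OC[C@@H]2C(=O)c2ccc(OCc3ccccc3)c(OC)c2)ccc1OCc1ccccc1 | intermediate
12 | (3S,4S)-3-hydroxy-3-(4-hydroxy-3-methoxybenzyl)-4-(4-hydroxy-3-methoxybenzoyl)dihydrofuran-2(3H)-one | COc1cc(C[C@@]2(O)C(=O)OC[C@@H]2C(=O)c2ccc(O)c(OC)c2)ccc1O | target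

Total step count: 6. Longest linear sequence: 6 steps (1 → 12); bromides 3 and 9 enter at steps 2 and 5.

Steps most likely to fail

Step 4. The one-flask sequence may stall after the transacylation, and excess formaldehyde may add a second time once the thiol ester re-enolises. Epimerisation at C4 may also be too slow, so that part of the material cannot close. A retro-aldol of the C3 alkoxide would erode the C3 configuration. The fallback sets out from 4 and comes back at 8, and separates the events while closing the four-membered ring by carboxyl activation. Acid 4 would be converted into its methyl ester F1 (MeI, K2CO3, DMF). The lithium enolate of F1 (LiHMDS, THF, −78 °C) would be hydroxymethylated with formaldehyde and the aldolate left to transacylate onto the dioxolanone, giving the hydroxy lactone ester F2. The C3 epimers of F2 would be equilibrated with catalytic DBU toward the isomer with the ester trans to the benzyl group. LiOH followed by HCl would give the hydroxy acid F3. Benzenesulfonyl chloride in pyridine at 0 °C (Adam-type β-lactonisation) would then close only the cis-hydroxy acid to 8.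

Step 5. The aryllithium may add a second time to the freed ketone, attack the γ-lactone carbonyl, or deprotonate the β-lactone instead of adding. The lithium aldolate may also fragment by retro-aldol before the quench. The fallback sets out from 8 and comes back at 11, and replaces the polar organometallic by a neutral cross-coupling. Thiolysis of 8 at the acyl carbon (PhSH, catalytic Et3N, CH2Cl2, 0 °C; the alkyl C–O carbon is quaternary and cannot be attacked) would give the cis-hydroxy thiol ester F4 with both centres untouched. Liebeskind–Srogl coupling of F4 with commercial 4-(benzyloxy)-3-methoxyphenylboronic acid (Pd2(dba)3, tri(2-furyl)phosphine, CuTC, THF, 50 °C) would form the same aryl–carbonyl bond without base and give 11.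

Step 6. The electron-rich aryl ketone may be over-reduced, followed by hydrogenolysis of the resulting benzylic C–O bond. The fallback sets out from 11 and comes back at 12 without any reducing agent. Both benzyl ethers would be cleaved by BCl3 in the presence of pentamethylbenzene as cation scavenger (CH2Cl2, −78 °C). No new compound is made on the way (F0).

Further compounds
F1 | step 4 | methyl 2-[(2S,4S)-4-[4-(benzyloxy)-3-methoxybenzyl]-2-tert-butyl-5-oxo-1,3-dioxolan-4-yl]acetate | CC(C)(C)[C@H]1O[C@@](Cc2ccc(OCc3ccccc3)c(OC)c2)(CC(=O)OC)C(=O)O1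
F2 | step 4 | methyl (3S,4S)-4-[4-(benzyloxy)-3-methoxybenzyl]-4-hydroxy-5-oxotetrahydrofuran-3-carboxylate | COc1cc(C[C@@]2(O)C(=O)OC[C@@H]2C(=O)OC)ccc1OCc1ccccc1
F3 | step 4 | (3S,4S)-4-[4-(benzyloxy)-3-methoxybenzyl]-4-hydroxy-5-oxotetrahydrofuran-3-carboxylic acid | COc1cc(C[C@@]2(O)C(=O)OC[C@@H]2C(=O)O)ccc1OCc1ccccc1
F4 | step 5 | S-phenyl (3S,4S)-4-[4-(benzyloxy)-3-methoxybenzyl]-4-hydroxy-5-oxotetrahydrofuran-3-carbothioate | COc1cc(C[C@@]2(O)C(=O)OC[C@@H]2C(=O)Sc2ccccc2)ccc1OCc1ccccc1
F0 | step 6 | none | none
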